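**Retrosynthetic overview**
1. Target 11 ⇒ 2,5-dihydroxy-3-alkylquinone 10, by selective O-methylation of the unhindered hydroxy-enone only.
2. 10 ⇒ commercial 2,5-dihydroxy-1,4-benzoquinone 8 + aldehyde 7; the ring–chain C–C bond is made by an intermolecular Knoevenagel (aldol-type) condensation with in situ Hantzsch-ester reduction.
3. 7 ⇒ (8Z,11Z)-dienol 6 ⇒ skipped diyne 5; cis-semihydrogenation sets both Z olefins.
4. 5 ⇒ non-8-yn-1-ol 3 + 1-bromohex-2-yne 2 (copper-mediated coupling); 2 comes from hex-2-yn-1-ol 1.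
5. No ring is formed; the quinone ring is bought intact as 8.

Assumption: the target has no stereocentre, so "single enantiomer" is read as the single (8Z,11Z) geometric isomer.

**Route**

Step 1
Reactants: 1 hex-2-yn-1-ol
Product: 2 1-bromohex-2-yne
Conditions: PBr3 (0.4 equiv), pyridine (0.1 equiv), Et2O, −10 °C → rt
Reagents that add atoms: phosphorus tribromide, BrP(Br)Br
Why: Bromination of a primary propargylic alcohol through its phosphite ester (SN2 displacement by bromide), run cold with catalytic pyridine so that no allenyl bromide forms.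

Step 2
Reactants: 2 1-bromohex-2-yne; 3 non-8-yn-1-ol
Product: 5 pentadeca-8,11-diyn-1-ol, via 1-iodohex-2-yne 4 (not isolated)
Conditions: CuI (1.0 equiv), NaI (1.0 equiv), Cs2CO3 (1.0 equiv), DMF, rt, 16 h
Reagents that add atoms: none
Why: Copper-mediated sp–sp3 coupling of a terminal alkyne with a propargylic halide (NaI converts 2 into the more reactive iodide 4 in the flask) gives the skipped 1,4-diyne, and the carbonate base tolerates the free hydroxyl.

Step 3
Reactants: 5 pentadeca-8,11-diyn-1-ol
Product: 6 (8Z,11Z)-pentadeca-8,11-dien-1-ol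
Conditions: H2 (1 atm), Ni2B made from Ni(OAc)2·4H2O (0.2 equiv) and NaBH4 (0.2 equiv), ethylenediamine (0.6 equiv), EtOH, rt; stopped after 2.0 equiv H2
Reagents that add atoms: none
Why: P-2 nickel semihydrogenation delivers H2 syn on the amine-poisoned nickel boride surface and stops at the alkene, which sets both the 8Z and the 11Z geometry.

Step 4
Reactants: 6 (8Z,11Z)-pentadeca-8,11-dien-1-ol
Product: 7 (8Z,11Z)-pentadeca-8,11-dienal
Conditions: PhI(OAc)2 (1.1 equiv), TEMPO (0.1 equiv), CH2Cl2, rt, 3 h; used at once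
Reagents that add atoms: none
Why: TEMPO-catalysed oxoammonium oxidation with PhI(OAc)2 as terminal oxidant stops at the aldehyde and is mild enough to leave the skipped (Z,Z)-diene unisomerised.

Step 5
Reactants: 7 (8Z,11Z)-pentadeca-8,11-dienal; 8 2,5-dihydroxy-1,4-benzoquinone (2.0 equiv)
Product: 10 2,5-dihydroxy-3-[(8Z,11Z)-pentadeca-8,11-dien-1-yl]-1,4-benzoquinone, via alkylidene trione 9 (not isolated)
Conditions: L-proline (20 mol %), Hantzsch ester (diethyl 2,6-dimethyl-1,4-dihydropyridine-3,5-dicarboxylate, 1.1 equiv), CH2Cl2, rt, 24 h, argon, dark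
Reagents that add atoms: none
Why: Proline-catalysed Knoevenagel (aldol-type) condensation of the enolic C3–H of the vinylogous acid 8 with aldehyde 7 forms the ring–chain C–C bond, and the electrophilic alkylidene trione 9 is reduced at once by conjugate hydride transfer from the Hantzsch ester (three-component reductive alkylation), with excess 8 suppressing double alkylation.

Step 6
Reactants: 10 2,5-dihydroxy-3-[(8Z,11Z)-pentadeca-8,11-dien-1-yl]-1,4-benzoquinone
Product: 11 sorgoleone-360, 2-hydroxy-5-methoxy-3-[(8Z,11Z)-pentadeca-8,11-dien-1-yl]-1,4-benzoquinone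
Conditions: HCl (1.25 M in MeOH, anhydrous), 45 °C, 4 h, followed by TLC
Reagents that add atoms: methanol, CO
Why: In this acid-catalysed vinylogous Fischer esterification, MeOH condenses only with the unhindered hydroxy-enone next to C6–H, because the hydroxyl flanked by the C3 chain is shielded and its ether would be twisted out of conjugation, and methanolic HCl does not isomerise the Z olefins.

**Compound list**
1 | hex-2-yn-1-ol | CCCC#CCO | starting material
2 | 1-bromohex-2-yne | CCCC#CCBr | intermediate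
3 | non-8-yn-1-ol | C#CCCCCCCCO | starting material
4 | 1-iodohex-2-yne | CCCC#CCI | intermediate (not isolated)
5 | pentadeca-8,11-diyn-1-ol | CCCC#CCC#CCCCCCCCO | intermediate
6 | (8Z,11Z)-pentadeca-8,11-dien-1-ol | CCC/C=C\C/C=C\CCCCCCCO | intermediate
7 | (8Z,11Z)-pentadeca-8,11-dienal | CCC/C=C\C/C=C\CCCCCCC=O | intermediate
8 | 2,5-dihydroxy-1,4-benzoquinone | O=C1C=C(O)C(=O)C=C1O | starting material
9 | 5-hydroxy-3-[(8Z,11Z)-pentadeca-8,11-dien-1-ylidene]cyclohex-5-ene-1,2,4-trione (alkylidene trione, exocyclic C=C geometry undefined) | CCC/C=C\C/C=C\CCCCCCC=C1C(=O)C(=O)C=C(O)C1=O | intermediate (not isolated)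
10 | 2,5-dihydroxy-3-[(8Z,11Z)-pentadeca-8,11-dien-1-yl]-1,4-benzoquinone | CCC/C=C\C/C=C\CCCCCCCC1=C(O)C(=O)C=C(O)C1=O | intermediate
11 | sorgoleone-360, 2-hydroxy-5-methoxy-3-[(8Z,11Z)-pentadeca-8,11-dien-1-yl]-1,4-benzoquinone | CCC/C=C\C/C=C\CCCCCCCC1=C(O)C(=O)C=C(OC)C1=O | target

**Step count**
Total steps: 6. Longest linear sequence: 6 (1 → 2 → 5 → 6 → 7 → 10 → 11).

**Steps most likely to fail, with fallbacks**

Step 3 (over-reduction or partial E-isomer in the double semihydrogenation). The fallback sets out from 5 and comes back at 6, replacing catalytic hydrogenation by stoichiometric hydroboration–protonolysis. Diyne 5 is silylated (TBSCl, imidazole, DMF) to tert-butyl(dimethyl)(pentadeca-8,11-diyn-1-yloxy)silane F1. Dicyclohexylborane (2.2 equiv, THF, 0 °C) adds syn once to each triple bond to give the bis(alkenyl)borane F2, drawn as one regioisomer since the regiochemistry is irrelevant. Protonolysis of both C–B bonds with AcOH, with retention, gives tert-butyl(dimethyl)[(8Z,11Z)-pentadeca-8,11-dien-1-yloxy]silane F3. n-Bu4NF in THF then returns dienol 6.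

Step 5 (low conversion or double alkylation in the reductive alkylation). The fallback sets out from 6 and comes back at 11, attaching the chain to an arene by alkylation and making the quinone afterwards. Dienol 6 is brominated (CBr4, PPh3, CH2Cl2, 0 °C) to (8Z,11Z)-1-bromopentadeca-8,11-diene F4. Commercial 1,2,4,5-tetramethoxybenzene (COc1cc(OC)c(OC)cc1OC) is ortho-lithiated (n-BuLi, THF, 0 °C) and alkylated with F4 (DMPU, −78 °C → rt) to 1,2,4,5-tetramethoxy-3-[(8Z,11Z)-pentadeca-8,11-dien-1-yl]benzene F5. Oxidative demethylation with (NH4)2Ce(NO3)6 (MeCN/H2O, 0 °C) gives 2,5-dimethoxy-3-[(8Z,11Z)-pentadeca-8,11-dien-1-yl]-1,4-benzoquinone F6. Brief treatment with 60% HClO4 in dioxane at rt hydrolyses selectively the twisted methoxy group next to the chain and gives 11.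

Step 6 (incomplete regioselectivity or over-methylation). The fallback sets out from 8, uses aldehyde 7, and comes back at 11, fixing the O-methyl pattern before the C–C bond is made. Quinone 8 is etherified twice (HCl in MeOH, reflux) to 2,5-dimethoxy-1,4-benzoquinone F7. One equivalent of NaOH in aqueous MeOH at 0 °C, then acidification, gives 2-hydroxy-5-methoxy-1,4-benzoquinone F8; the vinylogous carboxylate formed resists a second hydrolysis. The proline/Hantzsch-ester reductive alkylation of step 5 is then run on F8 with 7. It can occur only at the single enolic C–H next to the hydroxyl, passes through the alkylidene trione F9, and gives 11 directly.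

**Further compounds**
F1 | step 3 | tert-butyl(dimethyl)(pentadeca-8,11-diyn-1-yloxy)silane | CCCC#CCC#CCCCCCCCO[Si](C)(C)C(C)(C)C
F2 | step 3 | bis(alkenyl)borane from double syn-hydroboration of F1 with dicyclohexylborane (8,12-diboryl regioisomer drawn) | CCC/C(B(C1CCCCC1)C1CCCCC1)=C\C/C=C(\CCCCCCCO[Si](C)(C)C(C)(C)C)B(C1CCCCC1)C1CCCCC1
F3 | step 3 | tert-butyl(dimethyl)[(8Z,11Z)-pentadeca-8,11-dien-1-yloxy]silane | CCC/C=C\C/C=C\CCCCCCCO[Si](C)(C)C(C)(C)C
F4 | step 5 | (8Z,11Z)-1-bromopentadeca-8,11-diene | CCC/C=C\C/C=C\CCCCCCCBr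
F5 | step 5 | 1,2,4,5-tetramethoxy-3-[(8Z,11Z)-pentadeca-8,11-dien-1-yl]benzene | CCC/C=C\C/C=C\CCCCCCCc1c(OC)c(OC)cc(OC)c1OC
F6 | step 5 | 2,5-dimethoxy-3-[(8Z,11Z)-pentadeca-8,11-dien-1-yl]-1,4-benzoquinone | CCC/C=C\C/C=C\CCCCCCCC1=C(OC)C(=O)C=C(OC)C1=O
F7 | step 6 | 2,5-dimethoxy-1,4-benzoquinone | COC1=CC(=O)C(OC)=CC1=O
F8 | step 6 | 2-hydroxy-5-methoxy-1,4-benzoquinone | COC1=CC(=O)C(O)=CC1=O
F9 | step 6 | 5-methoxy-3-[(8Z,11Z)-pentadeca-8,11-dien-1-ylidene]cyclohex-5-ene-1,2,4-trione | CCC/C=C\C/C=C\CCCCCCC=C1C(=O)C(=O)C=C(OC)C1=O
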